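**Strategy.** Ring B is cut across C5–C6 and C8–C9, which leaves a ring A ketone that carries the quaternary C10 with a chloromethyl arm (C9) and the symmetrical diene diester dimethyl 2,3-dimethylenesuccinate. The route exploits the 1,4-placement of oxygen at C5 and C8 across ring B and the hidden twofold symmetry of the C8–C7–C11(=C13)–C12 array. In one SmI2 operation the C5 ketyl adds to a methylene terminus of the diene and the C9 organosamarium acylates the neighbouring ester, so that ring B closes with the C8 carbonyl, the C5 oxygen and the intact methyl acrylate in place. Oxidation-state adjustment of ring A, two acylations and a Schenck ene reaction complete the target.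

Key step: step 6

Remark: eudesmane numbering (ring A C1–C5, C10; ring B C5–C10; C14 on C10, C15 on C4, C11–C13 on C7; 10β-methyl series) is used for all bicyclic compounds and the atoms they come from. Compounds 1 and 7 are taken as purchasable, and the ligand antipodes in steps 2 and 4 are those that give the configurations drawn.

**Step 1**
Reactants: 1 2,6-dimethylcyclohex-2-en-1-one
Product: 2 [(2,6-dimethylcyclohexa-1,5-dien-1-yl)oxy]trimethylsilane
Conditions: LiN(i-Pr)2, THF, −78 °C; TMSCl, −78 °C to rt
Reagents that add atoms: chlorotrimethylsilane, C[Si](C)(C)Cl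
Why: Kinetic α′-deprotonation of the enone at the C6 methine and O-silylation (silyl enol ether formation) should give the cross-conjugated 2-siloxydiene, which erases the stereocentre of racemic 1.

**Step 2**
Reactants: 2 [(2,6-dimethylcyclohexa-1,5-dien-1-yl)oxy]trimethylsilane
Product: 3 (R)-6-(hydroxymethyl)-2,6-dimethylcyclohex-2-en-1-one
Conditions: aq. HCHO, Sc(OTf)3 (10 mol %), (S,S)-6,6′-bis(1-hydroxy-2,2-dimethylpropyl)-2,2′-bipyridine (12 mol %), DME/H2O, −20 °C
Reagents that add atoms: formaldehyde, C=O
Why: Chiral Lewis acid catalysed aqueous Mukaiyama aldol reaction (hydroxymethylation) in which the scandium–bipyridine complex binds formaldehyde and shields one face of the tetrasubstituted enol ether carbon, so the quaternary centre (C10 of the target) should form as R under ligand control.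

**Step 3**
Reactants: 3 (R)-6-(hydroxymethyl)-2,6-dimethylcyclohex-2-en-1-one
Product: 4 (S)-6-(chloromethyl)-2,6-dimethylcyclohex-2-en-1-one
Conditions: PPh3, CCl4, MeCN, 60 °C
Reagents that add atoms: tetrachloromethane, ClC(Cl)(Cl)Cl
Why: Appel reaction of the neopentyl-type primary alcohol through the alkoxyphosphonium chloride; the neutral medium avoids retro-aldol loss of formaldehyde, and the stereocentre is untouched (the descriptor changes only by priority).

**Step 4**
Reactants: 4 (S)-6-(chloromethyl)-2,6-dimethylcyclohex-2-en-1-one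
Product: 6 (2R,3R,6S)-6-(chloromethyl)-3-hydroxy-2,6-dimethylcyclohexan-1-one, via boryl ketone 5 (not isolated)
Conditions: B2pin2, CuCl (5 mol %), 2,3-bis(tert-butylmethylphosphino)quinoxaline (6 mol %, the enantiomer that delivers the 3R alcohol), NaOt-Bu (10 mol %), MeOH, THF, 0 °C; then NaBO3·4H2O, THF/H2O, rt
Reagents that add atoms: sodium perborate, [Na+].[O-]OB=O; bis(pinacolato)diboron, CC1(C)OB(OC1(C)C)B1OC(C)(C)C(C)(C)O1 (boron of 5)
Why: Copper-catalysed asymmetric conjugate borylation followed by C–B oxidation with retention; the ligand-bound copper boryl should add to C3 on the face that puts oxygen trans to the quaternary methyl (cis to the chloromethyl arm), and protonation of the enolate anti to boron places the C2 methyl cis to it.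

**Step 5**
Reactants: 7 methyl 2-bromoacrylate
Product: 8 dimethyl 2,3-dimethylenesuccinate
Conditions: NiCl2(PPh3)2 (10 mol %), Zn, Et4NI, THF, 50 °C (BHT; product used fresh)
Reagents that add atoms: methyl 2-bromoacrylate (second molecule of 7), C=C(Br)C(=O)OC
Why: Nickel-catalysed reductive homocoupling of an alkenyl bromide (Ullmann-type): zinc reduces NiCl2(PPh3)2 to zerovalent nickel, which inserts into the C–Br bond of two molecules of 7 in turn and joins their α-carbons by reductive elimination to the symmetrical diene diester; no stereocentre is formed.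

**Step 6**
Reactants: 6 (2R,3R,6S)-6-(chloromethyl)-3-hydroxy-2,6-dimethylcyclohexan-1-one, 8 dimethyl 2,3-dimethylenesuccinate
Product: 10 methyl 3α,5α-dihydroxy-8-oxo-4βH-eudesm-11(13)-en-12-oate as a mixture of C7 epimers, via spirolactone 9 (not isolated)
Conditions: SmI2 (4.5 equiv), THF, −78 to 0 °C, dark, slow addition of 8; then visible light, rt; aq. NH4Cl
Reagents that add atoms: none
Why: SmI2 reduces the C5 ketone of 6, held in a chelate with the cis 3-oxygen, to a ketyl that adds to a methylene terminus of 8 (C5–C6); the delocalised radical is reduced, the samarium enolate is protonated at C7 by the substrate hydroxyl (so no external proton source is left over), and the C5 alkoxide closes γ-lactone 9 on the proximal ester (5-exo-trig O-acylation). Photoexcited SmI2 then cleaves the neopentyl C–Cl bond and the C9 organosamarium adds to the lactone carbonyl (C8–C9), a 5-exo-trig closure through O5 that is a 6-exo-trig closure of ring B along the carbon chain; the bridged hemiketal opens to the 5-hydroxy 8-ketone on work-up. The closest known reaction type is the sequenced samarium-mediated intermolecular ketyl–olefin coupling/intramolecular nucleophilic acyl substitution of chloro ketones with acrylates, each bond joining two carbons of like polarity by reduction. C5 is set by the chelate, which keeps the ketyl oxygen α and sends the acceptor to the equatorial β side (5α-O trans to the angular methyl); C10 comes from 6 unchanged; C7 is formed without control and is corrected in step 7. The step needs ketyl coupling to outrun both reduction of 8 and cleavage of the C–Cl bond, which the dark, cold first stage and slow addition of 8 should secure; the quaternary C10 makes loss of HCl from the β-chloro ketone impossible, and the twofold symmetry of 8 removes any regiochemical issue while its second half survives as the methyl acrylate.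

**Step 7**
Reactants: 10 methyl 3α,5α-dihydroxy-8-oxo-4βH-eudesm-11(13)-en-12-oate (C7 epimers)
Product: 11 methyl 3α,5α-dihydroxy-8-oxo-4βH,7αH-eudesm-11(13)-en-12-oate
Conditions: KOt-Bu (3.5 equiv), THF, −40 °C; inverse quench into AcOH, THF, −78 °C
Reagents that add atoms: none
Why: Deconjugative kinetic protonation of an extended enolate: KOt-Bu forms the thermodynamic C7–C8 dienolate from both C7 epimers (and from any conjugated 7(11)-ene), and the fast acid quench should protonate C7 from the α face along the chair-like axial trajectory, assisted by the syn-axial 5α-alkoxide, which places the acrylate side chain equatorial (7β).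

**Step 8**
Reactants: 11 methyl 3α,5α-dihydroxy-8-oxo-4βH,7αH-eudesm-11(13)-en-12-oate
Product: 12 methyl 5α-hydroxy-3,8-dioxo-4βH,7αH-eudesm-11(13)-en-12-oate
Conditions: Dess–Martin periodinane, CH2Cl2, 0 °C to rt
Reagents that add atoms: none
Why: Dess–Martin oxidation of the secondary 3α-alcohol; the tertiary alcohol is inert and the non-basic medium avoids retro-aldol cleavage of the β-ketol and epimerisation at C7.

**Step 9**
Reactants: 12 methyl 5α-hydroxy-3,8-dioxo-4βH,7αH-eudesm-11(13)-en-12-oate
Product: 13 methyl 3,8-dioxo-7αH-eudesma-4,11(13)-dien-12-oate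
Conditions: Martin sulfurane, CH2Cl2, 0 °C to rt
Reagents that add atoms: none
Why: Dehydration of the tertiary β-hydroxy ketone with Martin sulfurane (anti elimination) should remove the acidic axial 4β-hydrogen with the 5α-hydroxyl to give the conjugated Δ4-3-ketone, erasing the auxiliary stereocentres at C4 and C5.

**Step 10**
Reactants: 13 methyl 3,8-dioxo-7αH-eudesma-4,11(13)-dien-12-oate
Product: 14 methyl 3β,8β-dihydroxy-7αH-eudesma-4,11(13)-dien-12-oate
Conditions: NaBH4, CeCl3·7H2O, MeOH/CH2Cl2, −78 °C; aq. NH4Cl quench at −78 °C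
Reagents that add atoms: none
Why: Luche reduction (1,2-selective): hydride should attack the enone carbonyl from the α face to give the pseudo-equatorial 3β-alcohol and the C8 ketone equatorially from the α face, the β face being blocked by the 1,3-diaxial angular methyl, to give the axial 8β-alcohol cis to the C7 side chain; the acrylate is untouched and the cold quench is meant to forestall lactonisation.

**Step 11**
Reactants: 14 methyl 3β,8β-dihydroxy-7αH-eudesma-4,11(13)-dien-12-oate
Product: 15 methyl 8β-hydroxy-3β-(2-methylpropanoyloxy)-7αH-eudesma-4,11(13)-dien-12-oate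
Conditions: (i-PrCO)2O (1.05 equiv), DMAP (cat.), Et3N, CH2Cl2, −40 °C
Reagents that add atoms: isobutyric anhydride, CC(C)C(=O)OC(=O)C(C)C
Why: DMAP-catalysed acylation should differentiate the alcohols sterically: the equatorial allylic 3β-hydroxyl reacts, while the axial 8β-hydroxyl, 1,3-diaxial to the angular methyl and flanked by the C7 substituent, is left.

**Step 12**
Reactants: 15 methyl 8β-hydroxy-3β-(2-methylpropanoyloxy)-7αH-eudesma-4,11(13)-dien-12-oate
Product: 16 methyl 8β-acetoxy-3β-(2-methylpropanoyloxy)-7αH-eudesma-4,11(13)-dien-12-oate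
Conditions: Ac2O, DMAP, pyridine, CH2Cl2, rt
Reagents that add atoms: acetic anhydride, CC(=O)OC(C)=O
Why: DMAP-catalysed acetylation (nucleophilic acyl-transfer catalysis) of the remaining hindered axial alcohol; no stereocentre changes.

**Step 13**
Reactants: 16 methyl 8β-acetoxy-3β-(2-methylpropanoyloxy)-7αH-eudesma-4,11(13)-dien-12-oate
Product: 17 methyl 8β-acetoxy-5α-hydroperoxy-3β-(2-methylpropanoyloxy)-7αH-eudesma-4(15),11(13)-dien-12-oate (CNP0244758.1)
Conditions: O2, tetraphenylporphyrin (cat.), visible light, CH2Cl2, −20 °C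
Reagents that add atoms: dioxygen, O=O
Why: Schenck ene reaction: singlet oxygen should approach the tetrasubstituted C4–C5 alkene from the α face, anti to the axial angular methyl, bond to C5 and abstract a C15 methyl hydrogen, giving the 5α-hydroperoxide and the 4(15)-alkene; H-3 geminal to the acyloxy group is not abstracted, the acrylate is inert, and abstraction of H-6α to the 4α-hydroperoxy-5-ene is the competing path to be separated.

**Compound list**
1 | 2,6-dimethylcyclohex-2-en-1-one (racemic) | CC1=CCCC(C)C1=O | starting material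
2 | [(2,6-dimethylcyclohexa-1,5-dien-1-yl)oxy]trimethylsilane | CC1=CCCC(C)=C1O[Si](C)(C)C | intermediate
3 | (R)-6-(hydroxymethyl)-2,6-dimethylcyclohex-2-en-1-one | OC[C@@]1(C)CCC=C(C)C1=O | intermediate
4 | (S)-6-(chloromethyl)-2,6-dimethylcyclohex-2-en-1-one | ClC[C@@]1(C)CCC=C(C)C1=O | intermediate
5 | boryl ketone: 6-(chloromethyl)-2,6-dimethyl-3-(4,4,5,5-tetramethyl-1,3,2-dioxaborolan-2-yl)cyclohexan-1-one, boron cis to the C2 methyl and to the chloromethyl group | ClC[C@@]1(C)CC[C@@H](B2OC(C)(C)C(C)(C)O2)[C@@H](C)C1=O | intermediate (not isolated)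
6 | (2R,3R,6S)-6-(chloromethyl)-3-hydroxy-2,6-dimethylcyclohexan-1-one (OH cis to the C2 methyl and to CH2Cl) | ClC[C@@]1(C)CC[C@@H](O)[C@@H](C)C1=O | intermediate
7 | methyl 2-bromoacrylate | C=C(Br)C(=O)OC | starting material
8 | dimethyl 2,3-dimethylenesuccinate | C=C(C(=O)OC)C(=C)C(=O)OC | intermediate
9 | spirolactone: methyl 2-[6-(chloromethyl)-9-hydroxy-6,10-dimethyl-2-oxo-1-oxaspiro[4.5]decan-3-yl]prop-2-enoate, lactone oxygen trans to the C6 methyl, C3 epimers | ClC[C@@]1(C)CC[C@@H](O)[C@@H](C)[C@]12CC(C(=C)C(=O)OC)C(=O)O2 | intermediate (not isolated)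
10 | methyl 3α,5α-dihydroxy-8-oxo-4βH-eudesm-11(13)-en-12-oate, C7 epimers | C=C(C(=O)OC)C1C[C@@]2(O)[C@H](C)[C@H](O)CC[C@]2(C)CC1=O | intermediate
11 | methyl 3α,5α-dihydroxy-8-oxo-4βH,7αH-eudesm-11(13)-en-12-oate | C=C(C(=O)OC)[C@H]1C[C@@]2(O)[C@H](C)[C@H](O)CC[C@]2(C)CC1=O | intermediate
12 | methyl 5α-hydroxy-3,8-dioxo-4βH,7αH-eudesm-11(13)-en-12-oate | C=C(C(=O)OC)[C@H]1C[C@@]2(O)[C@H](C)C(=O)CC[C@]2(C)CC1=O | intermediate
13 | methyl 3,8-dioxo-7αH-eudesma-4,11(13)-dien-12-oate | C=C(C(=O)OC)[C@H]1CC2=C(C)C(=O)CC[C@]2(C)CC1=O | intermediate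
14 | methyl 3β,8β-dihydroxy-7αH-eudesma-4,11(13)-dien-12-oate | C=C(C(=O)OC)[C@H]1CC2=C(C)[C@@H](O)CC[C@]2(C)C[C@H]1O | intermediate
15 | methyl 8β-hydroxy-3β-(2-methylpropanoyloxy)-7αH-eudesma-4,11(13)-dien-12-oate | C=C(C(=O)OC)[C@H]1CC2=C(C)[C@@H](OC(=O)C(C)C)CC[C@]2(C)C[C@H]1O | intermediate
16 | methyl 8β-acetoxy-3β-(2-methylpropanoyloxy)-7αH-eudesma-4,11(13)-dien-12-oate | C=C(C(=O)OC)[C@H]1CC2=C(C)[C@@H](OC(=O)C(C)C)CC[C@]2(C)C[C@H]1OC(C)=O | intermediate
17 | methyl 8β-acetoxy-5α-hydroperoxy-3β-(2-methylpropanoyloxy)-7αH-eudesma-4(15),11(13)-dien-12-oate, (3S,5S,7R,8R,10R) | C=C(C(=O)OC)[C@H]1C[C@@]2(OO)C(=C)[C@@H](OC(=O)C(C)C)CC[C@]2(C)C[C@H]1OC(C)=O | target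

**Total step count:** 13. **Longest linear sequence:** 12 (steps 1–4 and 6–13).

**Steps most likely to fail**

Step 6. Reductive oligomerisation of the electron-poor diene 8 may outrun its coupling with the hindered ketyl, and the acrylate may be over-reduced during the photochemical stage. The fallback sets out from 6 and 8 and comes back at 10. One acrylate of 8 is masked by conjugate addition of dimethylamine (Me2NH, MeOH, 0 °C) to give dimethyl 2-[(dimethylamino)methyl]-3-methylidenebutanedioate F1, an ordinary 2-substituted acrylate. The same two-stage SmI2 sequence with 6 should then give methyl 13-(dimethylamino)-3α,5α-dihydroxy-8-oxo-4βH-eudesman-12-oate F2. Exhaustive methylation (MeI, MeCN) should give the ammonium salt methyl 3α,5α-dihydroxy-8-oxo-13-(trimethylammonio)-4βH-eudesman-12-oate iodide F3, and β-elimination with NaHCO3 unmasks the acrylate and returns 10.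

Step 7. Protonation of the dienolate at C13 (giving the conjugated 7(11)-ene) or from the wrong face may compete. The fallback sets out from 10 and comes back at 11. Conjugate addition of thiophenol (PhSH, cat. Et3N) masks the acrylate, so that C7 can be equilibrated thermodynamically (DBU) with no conjugated isomer as a sink, giving the equatorial sulfide methyl 3α,5α-dihydroxy-8-oxo-13-(phenylsulfanyl)-4βH,7αH-eudesman-12-oate F4. Oxidation (NaIO4) gives the sulfoxide methyl 3α,5α-dihydroxy-8-oxo-13-(phenylsulfinyl)-4βH,7αH-eudesman-12-oate F5, and thermal syn-elimination (toluene, 110 °C) regenerates the acrylate as 11.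

Step 2. Facial discrimination by the chiral scandium complex may be poor on this siloxydiene, eroding enantiopurity at the only stereocentre that is carried through. The fallback sets out from 2 and comes back at 3. An achiral Lewis acid (Yb(OTf)3, aq. HCHO, THF/H2O) gives racemic material, 3 together with its enantiomer (S)-6-(hydroxymethyl)-2,6-dimethylcyclohex-2-en-1-one F6. A lipase-catalysed kinetic resolution (immobilised Candida antarctica lipase B, vinyl acetate, hexane) is then expected to acetylate F6 to [(1S)-1,3-dimethyl-2-oxocyclohex-3-en-1-yl]methyl acetate F7 and leave 3, which is separated and carried on.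

**Further compounds**
F1 | step 6 | dimethyl 2-[(dimethylamino)methyl]-3-methylidenebutanedioate | C=C(C(=O)OC)C(CN(C)C)C(=O)OC
F2 | step 6 | methyl 13-(dimethylamino)-3α,5α-dihydroxy-8-oxo-4βH-eudesman-12-oate (C7 and C11 epimers) | COC(=O)C(CN(C)C)C1C[C@@]2(O)[C@H](C)[C@H](O)CC[C@]2(C)CC1=O
F3 | step 6 | methyl 3α,5α-dihydroxy-8-oxo-13-(trimethylammonio)-4βH-eudesman-12-oate iodide (C7 and C11 epimers) | COC(=O)C(C[N+](C)(C)C)C1C[C@@]2(O)[C@H](C)[C@H](O)CC[C@]2(C)CC1=O.[I-]
F4 | step 7 | methyl 3α,5α-dihydroxy-8-oxo-13-(phenylsulfanyl)-4βH,7αH-eudesman-12-oate (C11 epimers) | COC(=O)C(CSc1ccccc1)[C@H]1C[C@@]2(O)[C@H](C)[C@H](O)CC[C@]2(C)CC1=O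
F5 | step 7 | methyl 3α,5α-dihydroxy-8-oxo-13-(phenylsulfinyl)-4βH,7αH-eudesman-12-oate | COC(=O)C(CS(=O)c1ccccc1)[C@H]1C[C@@]2(O)[C@H](C)[C@H](O)CC[C@]2(C)CC1=O
F6 | step 2 | (S)-6-(hydroxymethyl)-2,6-dimethylcyclohex-2-en-1-one | OC[C@]1(C)CCC=C(C)C1=O
F7 | step 2 | [(1S)-1,3-dimethyl-2-oxocyclohex-3-en-1-yl]methyl acetate | CC(=O)OC[C@]1(C)CCC=C(C)C1=O
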